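The flavone is cut through ring C (O1, C2, C3, C4, C4a, C8a) at C4a–C4, C4–C3 and O1–C2. One palladium-catalysed carbonylative annulation of an iodophenol with carbon monoxide and phenylacetylene builds the whole pyranone. It exploits the fact that the iodine-bearing C4a has a single free oxygen neighbour, the C8a hydroxyl beside C8. O5 is a methyl ether, and the second hydroxyl (future O7) is meta to C4a and cannot close, so the piperidine must end at C8, not C6. The precursor is 4-iodo-5-methoxyresorcinol bearing the (R)-N-methylpiperidine at C2, assembled from symmetric 5-methoxyresorcinol by Ellman sulfinimine chemistry.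

Key step: step 8

Remark: the Grignard addition of step 4 is assumed to follow the usual chelated (sulfinyl-oxygen-bound) chair model, which is why the (S)-sulfinamide is chosen for the (R) carbon; the configuration of 10 should be checked before going on.

Step 1
Reactants: 1 5-methoxyresorcinol (5-methoxybenzene-1,3-diol)
Product: 2 1-methoxy-3,5-bis(methoxymethoxy)benzene
Conditions: NaH (2.4 equiv), MOMCl (2.4 equiv), DMF, 0 °C → rt
Reagents that add atoms: chloromethyl methyl ether, COCCl
Why: Williamson O-alkylation of both phenoxides gives the bis-MOM acetal, which later directs the lithiation and comes off under mild acid while the methyl ether stays.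

Step 2
Reactants: 2 1-methoxy-3,5-bis(methoxymethoxy)benzene
Product: 4 4-methoxy-2,6-bis(methoxymethoxy)benzaldehyde, via aryllithium 3 (not isolated)
Conditions: n-BuLi, TMEDA, THF, 0 °C; then DMF, 0 °C → rt; aq. NH4Cl
Reagents that add atoms: N,N-dimethylformamide, CN(C)C=O
Why: Directed ortho-metalation should take place at the C–H flanked by the two strongly coordinating OMOM groups, and formylation of the aryllithium with DMF places the carbon substituent between the two masked hydroxyls and para to the methoxy.

Step 3
Reactants: 4 4-methoxy-2,6-bis(methoxymethoxy)benzaldehyde; 5 (S)-2-methylpropane-2-sulfinamide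
Product: 6 (S,E)-N-[4-methoxy-2,6-bis(methoxymethoxy)benzylidene]-2-methylpropane-2-sulfinamide
Conditions: Ti(OEt)4 (2 equiv), THF, 60 °C
Reagents that add atoms: none
Why: Ti(OEt)4-mediated Ellman condensation gives the (E)-N-sulfinyl aldimine and acts as water scavenger; the acetals are inert to it.

Step 4
Reactants: 6 (S,E)-N-sulfinyl aldimine; 7 1-bromo-4-chlorobutane
Product: 10 (2R)-2-[4-methoxy-2,6-bis(methoxymethoxy)phenyl]-1-[(S)-2-methylpropane-2-sulfinyl]piperidine, via 4-chlorobutylmagnesium bromide 8 (not isolated), via open-chain sulfinamide 9 (not isolated)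
Conditions: 7, Mg, THF, rt (forms 8); then 6, toluene, −78 → 0 °C; then t-BuOK, THF, 0 → 25 °C; chromatography to a single diastereomer
Reagents that add atoms: none
Why: Ellman 1,2-addition of the Grignard reagent through the chelated chair transition state should deliver the alkyl group to the Re face of the (S)-sulfinyl imine and so set the (R) benzylic centre, after which the sulfinamide anion closes the piperidine by 6-exo-tet N-alkylation on the chloride.

Step 5
Reactants: 10 (2R)-N-sulfinyl-2-arylpiperidine
Product: 12 (2R)-2-[4-methoxy-2,6-bis(methoxymethoxy)phenyl]-1-methylpiperidine, via secondary piperidine 11 (not isolated)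
Conditions: HCl (4 M in dioxane, 2.2 equiv), MeOH, 0 °C, 20 min; concentrate cold; then Et3N, 37 % aq. HCHO, NaBH(OAc)3, DCE, rt
Reagents that add atoms: formaldehyde, C=O
Why: Acidolysis of the N–S bond is much faster at 0 °C than cleavage of aryl MOM acetals, and reductive amination of the freed secondary amine with formaldehyde and NaBH(OAc)3 installs the N-methyl group without touching the stereocentre.

Step 6
Reactants: 12 (2R)-2-[4-methoxy-2,6-bis(methoxymethoxy)phenyl]-1-methylpiperidine
Product: 13 (2R)-2-[3-iodo-4-methoxy-2,6-bis(methoxymethoxy)phenyl]-1-methylpiperidine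
Conditions: NIS (1.05 equiv), MeCN, 0 °C → rt, dark
Reagents that add atoms: N-iodosuccinimide, O=C1CCC(=O)N1I
Why: Electrophilic aromatic iodination of the trioxygenated ring; the two open ring positions are equivalent (each lies between an OMOM and the OMe), so one equivalent of NIS should give a single mono-iodide with iodine next to the para-methoxy.

Step 7
Reactants: 13 (2R)-2-[3-iodo-4-methoxy-2,6-bis(methoxymethoxy)phenyl]-1-methylpiperidine
Product: 14 4-iodo-5-methoxy-2-[(2R)-1-methylpiperidin-2-yl]benzene-1,3-diol
Conditions: HCl (1.25 M in MeOH), 0 °C → rt; NaHCO3 work-up; used at once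
Reagents that add atoms: none
Why: Acid-catalysed acetal exchange with methanol removes both MOM groups as dimethoxymethane and leaves the methyl ether, the aryl iodide and the amine; both phenols can be freed because only the one beside iodine can take part in step 8.

Step 8
Reactants: 14 4-iodo-5-methoxy-2-[(2R)-1-methylpiperidin-2-yl]benzene-1,3-diol; 15 phenylacetylene; 16 carbon monoxide
Product: 18 7-hydroxy-5-methoxy-8-[(2R)-1-methylpiperidin-2-yl]-2-phenyl-4H-chromen-4-one, via ynone 17 (not isolated)
Conditions: PdCl2(dppf) (5 mol %), 15 (1.5 equiv), CO (3 bar), Et2NH, DMF, 45 °C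
Reagents that add atoms: none
Why: Oxidative addition of Pd(0) to the aryl C–I bond and migratory insertion of CO give an acylpalladium that is alkynylated by phenylacetylene (copper-free, amine-assisted) to the o-hydroxyaryl ynone 17. The phenol oxygen next to the new ketone then adds to the phenyl-bearing alkyne carbon in a 6-endo-dig oxa-Michael closure, relayed by reversible diethylamine addition to the ynone (β-amino enone, then addition–elimination), which shuts off the 5-exo route to an aurone. The closest known reaction type is the Pd-catalysed carbonylative Sonogashira annulation of o-iodophenols and terminal alkynes to flavones in secondary-amine media. No stereocentre is created and the existing benzylic centre takes no part; the temperature is kept low so that this centre is not disturbed. The selectivity needed is 8- over 6-attachment of the piperidine, and the substrate secures it: the acyl carbon lies between a methyl ether and one hydroxyl (the one beside the piperidine carbon), while the other hydroxyl is meta to it and out of reach. Carbonylation should outrun direct alkynylation and benzofuran formation because the aryl-palladium is electron-rich and hindered, no copper is present and CO is under pressure.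

Step 9
Reactants: 18 7-hydroxy-5-methoxy-8-[(2R)-1-methylpiperidin-2-yl]-2-phenyl-4H-chromen-4-one
Product: 19 5,7-dihydroxy-8-[(2R)-1-methylpiperidin-2-yl]-2-phenyl-4H-chromen-4-one (target)
Conditions: BCl3 (4 equiv), CH2Cl2, −78 → 0 °C; MeOH, then aq. NaHCO3
Reagents that add atoms: none
Why: Lewis-acid ether cleavage by BCl3 is directed to the 5-methoxy group by the six-membered chelate with the peri C4 carbonyl and runs at a temperature too low for Wessely–Moser isomerisation or ionisation of the benzylic C–N bond.

Compound list
1 | 5-methoxyresorcinol (5-methoxybenzene-1,3-diol) | COc1cc(O)cc(O)c1 | starting material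
2 | 1-methoxy-3,5-bis(methoxymethoxy)benzene | COCOc1cc(OC)cc(OCOC)c1 | intermediate
3 | [4-methoxy-2,6-bis(methoxymethoxy)phenyl]lithium | [Li]c1c(OCOC)cc(OC)cc1OCOC | intermediate
4 | 4-methoxy-2,6-bis(methoxymethoxy)benzaldehyde | O=Cc1c(OCOC)cc(OC)cc1OCOC | intermediate
5 | (S)-2-methylpropane-2-sulfinamide | CC(C)(C)[S@](=O)N | starting material
6 | (S,E)-N-[4-methoxy-2,6-bis(methoxymethoxy)benzylidene]-2-methylpropane-2-sulfinamide | CC(C)(C)[S@](=O)/N=C/c1c(OCOC)cc(OC)cc1OCOC | intermediate
7 | 1-bromo-4-chlorobutane | ClCCCCBr | starting material
8 | 4-chlorobutylmagnesium bromide | ClCCCC[Mg]Br | intermediate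
9 | (S)-N-{(1R)-5-chloro-1-[4-methoxy-2,6-bis(methoxymethoxy)phenyl]pentyl}-2-methylpropane-2-sulfinamide | CC(C)(C)[S@](=O)N[C@H](CCCCCl)c1c(OCOC)cc(OC)cc1OCOC | intermediate
10 | (2R)-2-[4-methoxy-2,6-bis(methoxymethoxy)phenyl]-1-[(S)-2-methylpropane-2-sulfinyl]piperidine | CC(C)(C)[S@](=O)N1CCCC[C@@H]1c1c(OCOC)cc(OC)cc1OCOC | intermediate
11 | (2R)-2-[4-methoxy-2,6-bis(methoxymethoxy)phenyl]piperidine | N1CCCC[C@@H]1c1c(OCOC)cc(OC)cc1OCOC | intermediate
12 | (2R)-2-[4-methoxy-2,6-bis(methoxymethoxy)phenyl]-1-methylpiperidine | CN1CCCC[C@@H]1c1c(OCOC)cc(OC)cc1OCOC | intermediate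
13 | (2R)-2-[3-iodo-4-methoxy-2,6-bis(methoxymethoxy)phenyl]-1-methylpiperidine | CN1CCCC[C@@H]1c1c(OCOC)c(I)c(OC)cc1OCOC | intermediate
14 | 4-iodo-5-methoxy-2-[(2R)-1-methylpiperidin-2-yl]benzene-1,3-diol | CN1CCCC[C@@H]1c1c(O)c(I)c(OC)cc1O | intermediate
15 | phenylacetylene | C#Cc1ccccc1 | starting material
16 | carbon monoxide | [C-]#[O+] | starting material
17 | 1-{2,4-dihydroxy-6-methoxy-3-[(2R)-1-methylpiperidin-2-yl]phenyl}-3-phenylprop-2-yn-1-one | CN1CCCC[C@@H]1c1c(O)c(C(=O)C#Cc2ccccc2)c(OC)cc1O | intermediate
18 | 7-hydroxy-5-methoxy-8-[(2R)-1-methylpiperidin-2-yl]-2-phenyl-4H-chromen-4-one | CN1CCCC[C@@H]1c1c(O)cc(OC)c2c(=O)cc(-c3ccccc3)oc12 | intermediate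
19 | 5,7-dihydroxy-8-[(2R)-1-methylpiperidin-2-yl]-2-phenyl-4H-chromen-4-one | CN1CCCC[C@@H]1c1c(O)cc(O)c2c(=O)cc(-c3ccccc3)oc12 | target

Total step count: 9. Longest linear sequence: 9 steps (1 → 19).

Steps most likely to fail

1. Step 8. Oxidative addition at the hindered, very electron-rich C–I bond may be slow. Direct alkynylation without CO uptake, followed by 5-endo closure to a benzofuran, may compete, as may aminocarbonylation by diethylamine. Warming could also erode the configuration through reversible ionisation of the ortho-hydroxybenzylic C–N bond. The fallback sets out from 13 and forms the same three bonds stepwise. Iodine–magnesium exchange with i-PrMgCl·LiCl in THF at −10 °C should give the arylmagnesium chloride F1. Acylation with N-methoxy-N-methyl-3-phenylpropiolamide (Weinreb ketone synthesis) should give the bis-MOM ynone F2. Cold methanolic HCl then removes the acetals to give ynone 17, and diethylamine at room temperature closes it 6-endo to rejoin the route at 18.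

2. Step 4. The two ortho OMOM oxygens may bind magnesium in competition with the sulfinyl oxygen, giving poor or reversed facial selectivity, and addition to the hindered, electron-rich C=N bond may be sluggish. The fallback sets out from aryllithium 3 (made from 2 as in step 2) and sets the centre by catalysis instead of an auxiliary. Transmetalation with ZnCl2 gives the arylzinc chloride F3, and Negishi coupling with 2-bromopyridine (Pd/XPhos) gives the 2-arylpyridine F4. Benzyl bromide in MeCN gives the N-benzylpyridinium bromide F5. Iridium-catalysed asymmetric hydrogenation with a chiral bisphosphine, the ligand enantiomer chosen for the (R) product, should give the (R)-N-benzylpiperidine F6, which can be upgraded by crystallising a salt. H2, Pd/C and aqueous formaldehyde in MeOH then exchange benzyl for methyl through 11 and rejoin the route at 12.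

3. Step 7. Acid on the very electron-rich aryl iodide may cause proto-deiodination or iodine migration, and once the ortho phenols are free the benzylic C–N bond may ionise and partly racemise. The fallback sets out from 12 and reverses the order of deprotection and halogenation. Cold methanolic HCl removes both acetals before any iodine is present and should give the iodine-free diol F7. Mono-iodination with NIS (1.0 equiv) in MeCN at −40 °C, where the two open ring positions are again equivalent, rejoins the route at 14.

Further compounds
F1 | step 8 | chloro{6-methoxy-2,4-bis(methoxymethoxy)-3-[(2R)-1-methylpiperidin-2-yl]phenyl}magnesium | CN1CCCC[C@@H]1c1c(OCOC)c([Mg]Cl)c(OC)cc1OCOC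
F2 | step 8 | 1-{6-methoxy-2,4-bis(methoxymethoxy)-3-[(2R)-1-methylpiperidin-2-yl]phenyl}-3-phenylprop-2-yn-1-one | CN1CCCC[C@@H]1c1c(OCOC)c(C(=O)C#Cc2ccccc2)c(OC)cc1OCOC
F3 | step 4 | chloro[4-methoxy-2,6-bis(methoxymethoxy)phenyl]zinc | Cl[Zn]c1c(OCOC)cc(OC)cc1OCOC
F4 | step 4 | 2-[4-methoxy-2,6-bis(methoxymethoxy)phenyl]pyridine | COCOc1cc(OC)cc(OCOC)c1-c1ccccn1
F5 | step 4 | 1-benzyl-2-[4-methoxy-2,6-bis(methoxymethoxy)phenyl]pyridin-1-ium bromide | COCOc1cc(OC)cc(OCOC)c1-c1cccc[n+]1Cc1ccccc1.[Br-]
F6 | step 4 | (2R)-1-benzyl-2-[4-methoxy-2,6-bis(methoxymethoxy)phenyl]piperidine | C(c1ccccc1)N1CCCC[C@@H]1c1c(OCOC)cc(OC)cc1OCOC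
F7 | step 7 | 5-methoxy-2-[(2R)-1-methylpiperidin-2-yl]benzene-1,3-diol | CN1CCCC[C@@H]1c1c(O)cc(OC)cc1O
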